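**Strategy.** The target is a 3-bromocatechol (ring B: C1 and C2 bear the CH2 groups, C3 Br, C4/C5 OH, C6 H) carrying two identical 2,3-dibromo-4,5-dihydroxybenzyl groups. Everything rests on cutting the CH2–C1(ring B) bond of the benzyl group attached para to O4. The key step, an acid-catalysed dehydrative Friedel–Crafts benzylation, completes the triaryl skeleton in one operation. It exploits the free O4–H of ring B, whose ortho carbons are blocked (C3–Br, C5–OMe), so C1 (para) is the only open carbon it activates strongly. Its precursor is the B–C diarylmethane phenol, made with the same benzylic alcohol while O4 is masked as acetate, so that O5–Me directs to C2.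

Key step: step 7

Remark on the chemistry: the target has no stereogenic element, so no stereocontrol is required; ring A is the benzyl unit on C1 of ring B and ring C the benzyl unit on C2; 5-bromovanillin and 2-bromo-6-methoxyphenol are taken as commercial.

Step 1
Reactants: 1 5-bromovanillin (3-bromo-4-hydroxy-5-methoxybenzaldehyde)
Product: 2 2,3-dibromo-4-hydroxy-5-methoxybenzaldehyde
Conditions: Br2 (1.2 equiv), Fe powder (cat.), AcOH, rt → 60 °C
Reagents that add atoms: bromine, BrBr
Why: Electrophilic aromatic bromination, in which the free position para to the methoxy group is the activated one, so the second bromine should enter next to the first, as is established for 5,6-dibromovanillin.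

Step 2
Reactants: 2 2,3-dibromo-4-hydroxy-5-methoxybenzaldehyde
Product: 3 2,3-dibromo-4,5-dimethoxybenzaldehyde
Conditions: MeI, K2CO3, DMF, rt
Reagents that add atoms: iodomethane, CI
Why: Williamson O-methylation of the acidic phenol; aldehyde and aryl bromides are inert to these conditions.

Step 3
Reactants: 3 2,3-dibromo-4,5-dimethoxybenzaldehyde
Product: 4 (2,3-dibromo-4,5-dimethoxyphenyl)methanol
Conditions: NaBH4, MeOH–THF, 0 °C
Reagents that add atoms: none
Why: Chemoselective borohydride reduction of the aldehyde to the benzylic alcohol, which leaves aryl bromides and ethers untouched.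

Step 4
Reactants: 5 2-bromo-6-methoxyphenol
Product: 6 2-bromo-6-methoxyphenyl acetate
Conditions: Ac2O, pyridine, DMAP (cat.), CH2Cl2, rt
Reagents that add atoms: acetic anhydride, CC(=O)OC(C)=O
Why: DMAP-catalysed O-acetylation turns the phenol oxygen into a weak donor, so that in the next step the methoxy group alone decides the site of substitution (the guaiacol acetate principle).

Step 5
Reactants: 4 (2,3-dibromo-4,5-dimethoxyphenyl)methanol; 6 2-bromo-6-methoxyphenyl acetate
Product: 7 2-bromo-3-[(2,3-dibromo-4,5-dimethoxyphenyl)methyl]-6-methoxyphenyl acetate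
Conditions: TfOH (10 mol %), HFIP, 40 °C; acetate 6 in twofold excess, the excess recovered
Reagents that add atoms: none
Why: Dehydrative Friedel–Crafts benzylation, in which the methoxy-stabilised benzylic cation generated from 4 by the acid should attack 6 para to its methoxy group (ortho to Br), the site favoured in 3-haloanisoles, while the acetylated oxygen no longer directs.

Step 6
Reactants: 7 2-bromo-3-[(2,3-dibromo-4,5-dimethoxyphenyl)methyl]-6-methoxyphenyl acetate
Product: 8 2-bromo-3-[(2,3-dibromo-4,5-dimethoxyphenyl)methyl]-6-methoxyphenol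
Conditions: pyrrolidine (3 equiv), THF, rt; dilute HCl wash
Reagents that add atoms: none
Why: Aminolysis of the aryl acetate frees the phenol under mild, non-hydrolytic conditions that spare methyl ethers, aryl bromides and the diarylmethane.

Step 7
Reactants: 8 2-bromo-3-[(2,3-dibromo-4,5-dimethoxyphenyl)methyl]-6-methoxyphenol; 4 (2,3-dibromo-4,5-dimethoxyphenyl)methanol
Product: 9 2-bromo-3,4-bis[(2,3-dibromo-4,5-dimethoxyphenyl)methyl]-6-methoxyphenol
Conditions: TfOH (5 mol %), HFIP, rt; alcohol 4 (1.05 equiv) added slowly
Reagents that add atoms: none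
Why: TfOH in HFIP ionises alcohol 4 to its para-methoxy-stabilised benzylic cation, which is captured by the carbon para to the free hydroxyl of phenol 8; loss of a proton re-aromatises ring B and water is the only by-product. The closest known reaction type is the Brønsted-acid/HFIP-promoted (or AlCl3-mediated) Friedel–Crafts benzylation of phenols and aryl ethers with benzylic alcohols. No ring is closed and no stereocentre is formed. The step needs attack at C1 of ring B (not at C6 or at the free CH of ring C) and mono-benzylation: the free O4–H is the strongest donor present and its two ortho carbons carry Br and OMe, so the para carbon is the only strongly activated open site, whereas C6 is merely ortho to a methoxy group and ring C is deactivated by two bromines. O-Benzylation is reversible under acid and should funnel to the C-benzylated product, and the electrophile should hardly self-condense because its own ring has one free, bromine-deactivated position. Because the incoming and the resident benzyl groups are identical, any acid-induced benzyl exchange at C2 is degenerate.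

Step 8
Reactants: 9 2-bromo-3,4-bis[(2,3-dibromo-4,5-dimethoxyphenyl)methyl]-6-methoxyphenol
Product: 10 3-bromo-4,5-bis[(2,3-dibromo-4,5-dihydroxyphenyl)methyl]benzene-1,2-diol (target)
Conditions: BBr3 (10 equiv), CH2Cl2, −78 °C → rt; then ice/H2O, under argon
Reagents that add atoms: none
Why: Lewis-acid cleavage of all five aryl methyl ethers (BBr3 demethylation), which aryl bromides and diarylmethane links normally survive.

**Compound list**
1 | 5-bromovanillin (3-bromo-4-hydroxy-5-methoxybenzaldehyde) | COc1cc(C=O)cc(Br)c1O | starting material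
2 | 2,3-dibromo-4-hydroxy-5-methoxybenzaldehyde | COc1cc(C=O)c(Br)c(Br)c1O | intermediate
3 | 2,3-dibromo-4,5-dimethoxybenzaldehyde | COc1cc(C=O)c(Br)c(Br)c1OC | intermediate
4 | (2,3-dibromo-4,5-dimethoxyphenyl)methanol | COc1cc(CO)c(Br)c(Br)c1OC | intermediate
5 | 2-bromo-6-methoxyphenol | COc1cccc(Br)c1O | starting material
6 | 2-bromo-6-methoxyphenyl acetate | COc1cccc(Br)c1OC(C)=O | intermediate
7 | 2-bromo-3-[(2,3-dibromo-4,5-dimethoxyphenyl)methyl]-6-methoxyphenyl acetate | COc1ccc(Cc2cc(OC)c(OC)c(Br)c2Br)c(Br)c1OC(C)=O | intermediate
8 | 2-bromo-3-[(2,3-dibromo-4,5-dimethoxyphenyl)methyl]-6-methoxyphenol | COc1ccc(Cc2cc(OC)c(OC)c(Br)c2Br)c(Br)c1O | intermediate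
9 | 2-bromo-3,4-bis[(2,3-dibromo-4,5-dimethoxyphenyl)methyl]-6-methoxyphenol | COc1cc(Cc2cc(OC)c(OC)c(Br)c2Br)c(Cc2cc(OC)c(OC)c(Br)c2Br)c(Br)c1O | intermediate
10 | 3-bromo-4,5-bis[(2,3-dibromo-4,5-dihydroxyphenyl)methyl]benzene-1,2-diol | Oc1cc(Cc2cc(O)c(O)c(Br)c2Cc2cc(O)c(O)c(Br)c2Br)c(Br)c(Br)c1O | target

**Total step count:** 8. **Longest linear sequence:** 7 steps (steps 1, 2, 3, 5, 6, 7, 8).

**Steps most likely to fail**

Step 5. The benzyl cation may attack ortho to the methoxy group (para to Br) instead of para to it. The acetate may be lost under acid, after which benzylation would occur para to the freed hydroxyl. The deactivated ring may also react so slowly that the electrophile self-condenses. The fallback sets out from 6 and 4 and comes back at 7, replacing the electrophilic substitution by a cross-coupling at a halogen placed by a more selective halogenation. Acetate 6 is iodinated para to the methoxy group (NIS, TFA, MeCN) to give 2-bromo-3-iodo-6-methoxyphenyl acetate F1. Alcohol 4 is converted with SOCl2 into 2,3-dibromo-1-(chloromethyl)-4,5-dimethoxybenzene F2, and zinc insertion (Zn dust, LiCl, THF) gives (2,3-dibromo-4,5-dimethoxybenzyl)zinc chloride F3. Negishi coupling of F1 with F3 (Pd(PPh3)4, THF, rt) should engage the C–I bond in preference to the hindered C–Br bonds and tolerate the acetate, giving 7.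

Step 7. Site selectivity may erode (attack at C6 of ring B or on ring C), the product may be benzylated again, or acid may induce benzyl migration. The fallback sets out from 8 and comes back at 10. Phenol 8 is iodinated at the only open position para to the hydroxyl (NIS, MeCN, 0 °C) to give 2-bromo-3-[(2,3-dibromo-4,5-dimethoxyphenyl)methyl]-4-iodo-6-methoxyphenol F4. Methylation (MeI, K2CO3, DMF) gives 3-bromo-2-[(2,3-dibromo-4,5-dimethoxyphenyl)methyl]-1-iodo-4,5-dimethoxybenzene F5. Iodide-selective Negishi coupling with the benzylzinc reagent F3 of the preceding fallback (made from 4; Pd(PPh3)4, THF, rt) forms the same CH2–C1 bond and gives 3-bromo-1,2-bis[(2,3-dibromo-4,5-dimethoxyphenyl)methyl]-4,5-dimethoxybenzene F6. BBr3 under the conditions of step 8 then cleaves its six methyl ethers to give 10.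

Step 8. Cleavage of the five hindered ethers may stop short, the Lewis acid may transfer benzyl groups (retro-Friedel–Crafts at the oxygen-para diarylmethane carbons), and the tris-catechol may oxidise in air on work-up. The fallback removes the methyl groups before the union; it sets out from 8 and 3 and comes back at 10. BBr3 on 8 (three ethers, one diarylmethane link) gives 3-bromo-4-[(2,3-dibromo-4,5-dihydroxyphenyl)methyl]benzene-1,2-diol F7. BBr3 on aldehyde 3 gives 2,3-dibromo-4,5-dihydroxybenzaldehyde F8, which NaBH4 reduces to 3,4-dibromo-5-(hydroxymethyl)benzene-1,2-diol (lanosol) F9. F7 and F9 are then joined by the same acid-catalysed benzylation (TfOH cat., HFIP, rt, argon), which should again favour the carbon para to O4–H of ring B and give 10 directly.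

**Further compounds**
F1 | step 5 | 2-bromo-3-iodo-6-methoxyphenyl acetate | COc1ccc(I)c(Br)c1OC(C)=O
F2 | step 5 | 2,3-dibromo-1-(chloromethyl)-4,5-dimethoxybenzene | COc1cc(CCl)c(Br)c(Br)c1OC
F3 | step 5 | (2,3-dibromo-4,5-dimethoxybenzyl)zinc chloride | COc1cc(C[Zn]Cl)c(Br)c(Br)c1OC
F4 | step 7 | 2-bromo-3-[(2,3-dibromo-4,5-dimethoxyphenyl)methyl]-4-iodo-6-methoxyphenol | COc1cc(I)c(Cc2cc(OC)c(OC)c(Br)c2Br)c(Br)c1O
F5 | step 7 | 3-bromo-2-[(2,3-dibromo-4,5-dimethoxyphenyl)methyl]-1-iodo-4,5-dimethoxybenzene | COc1cc(I)c(Cc2cc(OC)c(OC)c(Br)c2Br)c(Br)c1OC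
F6 | step 7 | 3-bromo-1,2-bis[(2,3-dibromo-4,5-dimethoxyphenyl)methyl]-4,5-dimethoxybenzene | COc1cc(Cc2cc(OC)c(OC)c(Br)c2Br)c(Cc2cc(OC)c(OC)c(Br)c2Br)c(Br)c1OC
F7 | step 8 | 3-bromo-4-[(2,3-dibromo-4,5-dihydroxyphenyl)methyl]benzene-1,2-diol | Oc1ccc(Cc2cc(O)c(O)c(Br)c2Br)c(Br)c1O
F8 | step 8 | 2,3-dibromo-4,5-dihydroxybenzaldehyde | O=Cc1cc(O)c(O)c(Br)c1Br
F9 | step 8 | 3,4-dibromo-5-(hydroxymethyl)benzene-1,2-diol (lanosol) | OCc1cc(O)c(O)c(Br)c1Br
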